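All constants were set for the occasion; the flask was simulated.

Amounts first: we count each species as a fraction of its charge, and ask how much reagent is left once a given fraction of the substrate has become product.

    substrate + free catalyst → catalyst intermediate A (k1 = 0.19 M⁻¹ min⁻¹)
    reagent + released group ⇌ idle adduct, settled at all times (K2 = 4900 M⁻¹)
    free catalyst + impurity → spent catalyst (k3 = 7.6 M⁻¹ min⁻¹)
    catalyst intermediate B ⇌ released group + catalyst intermediate C (K4 = 0.12 M, k4 = 0.0096 min⁻¹)
    catalyst intermediate C → free catalyst + product (k5 = 0.13 min⁻¹)
    reagent + catalyst intermediate A → catalyst intermediate B (k6 = 0.15 M⁻¹ min⁻¹)

substrate 0.050 M; reagent 1.10 equiv; free catalyst 10 mol%; impurity 0.61 mM; time 40 h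

- amounts and yields of released group count idle adduct too
- run time (flask): 40 h

- part of the substrate that has reacted at 40 h
- share of the unused reagent that is free and not bound as idle adduct, at 40 h

In one turn, free catalyst takes up substrate to give intermediate A, A takes up reagent to give B, B releases the released group to become C, and C gives product and free catalyst. The released group then binds a second reagent as idle adduct, since the binding constant times the reagent charge is 270. So while reagent is ample each product costs two reagents. We call the two-for-one mark the product at which free reagent would be used up at that price, 55.0% of the substrate, which is half the charge ratio 1.10. While the price holds, the fraction of reagent left is one minus product over the mark.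

We let each impurity remove one catalyst, which leaves 8.78% of the substrate charge as live catalyst. At the charges, a turn takes 338 min. With nothing slowing, the run gives 62.3%, more than the mark, so this first extreme, with the price held, stops at 55.0%. In the second extreme the whole turn stretches as the fraction left below the mark shrinks; that fraction then decays exponentially, and product reaches 37.3%. But the two steps from B onward take 33.1% of the turn, a third, and their forward rates contain neither reagent nor substrate, so we go that share of the way up, to 43.1% product. Reacted substrate also counts what sits on the catalyst; by time within the turn we put that at the part after substrate uptake, 68.9% of the live catalyst, which gives 49.2% reacted. With adduct equal to product, 35.5% of the unused reagent is free.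

The forecast says 46% and 44%, on the same price: “Each turnover uses one reagent in the cycle and ties up about another as idle adduct”. Its free share is higher than ours, and its reacted part is lower than ours.

The flask gives 47.9% reacted and 39.2% free, both within the forecast's margin. At 40.0 h the idle adduct stands at 40.9% of the substrate charge, about the same as the product at 41.5%; the mark then gives 24.5% of the reagent left, and the flask holds 23.9%. In the neighbour flask charged with 0.0015 M of impurity, product at 36.1% after 40.0 h gives 34.4% by the mark, and that flask holds 33.6%.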